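**Retrosynthetic overview**
1. Locants: C1 = quaternary carbinol carbon bearing the (E)-but-2-enoyl group, then round the cycloheptane C2 (CHCH3), C3 (CHOH), C4 (CH2), C5 and C6 (lactone fusion, C6 carries the lactone oxygen), C7 (CH–O-isobutyryl); C8 = lactone CH(CH3); β = ring face of the C1 hydroxyl (target: 1β-OH, 2β-CH3, 3α-OH, 5β-C8, 6β-O, 7α-O, 8R).
2. Late disconnections: the enone C–C bond (C1 thioester + (E)-prop-1-enylboronic acid), the C7 isobutyrate, the C3 and C7 carbinols (C1-hydroxyl-directed reduction of a C3,C7-diketone) and the γ-lactone (C6 ketone reduction, transesterification with the C8 ester).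
3. Ring expansion: the cycloheptane arises from the cyclopentane C3–C4–C5–C6–C7 by retro-aldol cleavage of the C3–C7 bond of a cyclobutane C3–C7–C1–C2 (De Mayo sequence, strain release).
4. Key disconnection: C2–C3 and C1–C7 together, by intramolecular [2+2] photocycloaddition of the C7=C3 bond of a 3-alkoxy-2-silyloxycyclopent-2-enone (carbonyl = C6) to the C1=C2 bond of a 2-silyloxybut-2-enoate. Enabling feature: in the target C3, C7 and C6 all carry oxygen (enol-ether carbon, α-carbon and carbonyl carbon of a reductic-acid-type enone) and the C7 and C1 oxygens are vicinal, so one silicon atom can bridge them as a 1,3-dioxa-2-silolane.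
5. Ring order: cyclopentenone (bought as reductic acid) → dioxasilolane + cyclobutane (key step) → cycloheptane (ring expansion) → γ-lactone; absolute configuration from methyl (R)-lactate (C8), relayed to C5 and from there to C1/C2 in the key step.

Key step: step 6

Assumption: reductic acid is taken as a catalogue compound, and the two C5 epimers formed in step 3 are taken to be separable by chromatography.

Step 1
Reactants: 1 reductic acid (2,3-dihydroxycyclopent-2-en-1-one)
Product: 2 2-hydroxy-3-[(4-methoxybenzyl)oxy]cyclopent-2-en-1-one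
Conditions: 4-MeOC6H4CH2Cl, NaHCO3, DMF, rt
Reagents that add atoms: 4-methoxybenzyl chloride, COc1ccc(CCl)cc1
Why: Williamson-type O-alkylation of the vinylogous carboxylate, the only site that bicarbonate deprotonates, should give the vinylogous ester and leave the less acidic enol hydroxyl on the future C7 free; no stereocentre is formed.

Step 2
Reactants: 3 methyl (R)-lactate
Product: 4 methyl (2R)-2-[(trifluoromethylsulfonyl)oxy]propanoate
Conditions: Tf2O, 2,6-lutidine, CH2Cl2, −78 °C to 0 °C
Reagents that add atoms: trifluoromethanesulfonic anhydride, O=S(=O)(OS(=O)(=O)C(F)(F)F)C(F)(F)F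
Why: O-sulfonylation of the secondary alcohol leaves the C–O bond and hence the configuration untouched and gives an SN2-active α-triflyloxy ester.

Step 3
Reactants: 2 2-hydroxy-3-[(4-methoxybenzyl)oxy]cyclopent-2-en-1-one; 4 methyl (2R)-2-[(trifluoromethylsulfonyl)oxy]propanoate
Product: 5 methyl (2R)-2-{(1S)-3-hydroxy-4-[(4-methoxybenzyl)oxy]-2-oxocyclopent-3-en-1-yl}propanoate
Conditions: LiN(i-Pr)2 (2.1 equiv), THF, −78 °C; then 4, −78 °C to −40 °C; aq NH4Cl
Reagents that add atoms: none
Why: Dianion alkylation at the α′-carbon of the vinylogous ester (the Stork–Danheiser site, which should react before the enol oxyanion) is an SN2 displacement that sets C8 as R by inversion of the (R)-triflate, whereas the ring carbon C5 forms without inherent control, so the (1S) epimer is to be separated and the other recycled by base equilibration through the enol.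

Step 4
Reactants: 6 2-oxobutanoic acid
Product: 7 benzyl 2-oxobutanoate
Conditions: BnBr, KHCO3, DMF, rt
Reagents that add atoms: benzyl bromide, BrCc1ccccc1
Why: Carboxylate O-alkylation gives the benzyl ester, a placeholder for the acyl carbon that can be unmasked late by hydrogenolysis without touching the lactone or the isobutyrate.

Step 5
Reactants: 7 benzyl 2-oxobutanoate; 5 methyl (2R)-2-{(1S)-3-hydroxy-4-[(4-methoxybenzyl)oxy]-2-oxocyclopent-3-en-1-yl}propanoate
Product: 9 benzyl (Z)-2-{[({(4S)-4-[(2R)-1-methoxy-1-oxopropan-2-yl]-2-[(4-methoxybenzyl)oxy]-5-oxocyclopent-1-en-1-yl}oxy)diisopropylsilyl]oxy}but-2-enoate, via enol silyl triflate 8 (not isolated)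
Conditions: i-Pr2Si(OTf)2 (1.0 equiv), Et3N, CH2Cl2, −78 °C; then 5, Et3N, −78 °C to 0 °C
Reagents that add atoms: diisopropylsilyl bis(trifluoromethanesulfonate), CC(C)[Si](OS(=O)(=O)C(F)(F)F)(OS(=O)(=O)C(F)(F)F)C(C)C
Why: Soft enolisation and O-silylation of the α-keto ester (one enolisable side only, Z-enol ether expected) followed by silylation of the single enol hydroxyl of 5 is a stepwise unsymmetrical silyl ketal synthesis that creates no stereocentre.

Step 6
Reactants: 9 benzyl (Z)-2-{[({(4S)-4-[(2R)-1-methoxy-1-oxopropan-2-yl]-2-[(4-methoxybenzyl)oxy]-5-oxocyclopent-1-en-1-yl}oxy)diisopropylsilyl]oxy}but-2-enoate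
Product: 10 tetracyclic photoadduct (cyclobutane C3–C7–C1–C2 cis-fused to the C6 cyclopentanone and to a 2,2-diisopropyl-1,3-dioxa-2-silolane; cyclobutane anti to the C5 side chain; C1–O and C2–CH3 exo; CO2Bn endo)
Conditions: hν (300 nm lamps, Pyrex filter), degassed MeCN (0.005 M), 0 °C
Reagents that add atoms: none
Why: Excitation of the 2,3-dioxygenated cyclopentenone should give its triplet, whose α-carbon C7 adds to C1 of the tethered captodative alkene, and the resulting 1,4-biradical (C3 and C2) collapses to the cyclobutane, so that C7–C1 and C3–C2 are made in one operation. The closest known reaction type is the intramolecular enone–alkene [2+2] photocycloaddition of 2-(alkenyloxy)cycloalk-2-enones and of silicon-tethered dienes, used here as the first half of a De Mayo sequence. Ring closures: the dioxasilolane by 5-exo radical addition (rule of five), the cyclobutane by recombination of the 1,4-biradical, both necessarily cis-fused. Stereocontrol: the tether delivers the alkene to the enone face opposite the C5 side chain, which fixes C1 (and the transient C3 and C7 centres) relative to C5; the one-silicon bridge forces the C1 oxygen exo, cis to the C7 oxygen, and therefore the ester endo; the C2 methyl should take the exo position in the biradical closure, cis to the C1 oxygen as the target requires. The selectivity needed is straight (C7–C1, C3–C2) rather than crossed regiochemistry, and it is secured by the three-atom O–Si–O link of the 1,6-diene. The isopropyl groups on silicon and high dilution should favour cyclisation over E/Z decay of the enol ether and over dimerisation.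

Step 7
Reactants: 10 tetracyclic photoadduct
Product: 12 benzyl 1β,7β-O,O-(diisopropylsilylene)-1,7-dihydroxy-5β-[(2R)-1-methoxy-1-oxopropan-2-yl]-2β-methyl-3,6-dioxocycloheptane-1-carboxylate, via cyclobutanol 11 (not isolated)
Conditions: DDQ, CH2Cl2–pH 7 phosphate buffer (10:1), 0 °C to rt
Reagents that add atoms: none
Why: Oxidative removal of the 4-methoxybenzyl ether frees the tertiary cyclobutanol on C3, a strained aldol of the C6 ketone that should open by retro-aldol cleavage of the C3–C7 bond (second half of the De Mayo reaction) and so expand the five-membered ring to the cycloheptane-1,4-dione; C7 is reprotonated, presumably to the cis-fused silylene acetal, and this centre is erased again in step 10.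

Step 8
Reactants: 12 silylene-protected cycloheptane-3,6-dione
Product: 14 silylene-protected 3β-hydroxy cis-γ-lactone benzyl ester, via dihydroxy methyl ester 13 (not isolated)
Conditions: LiBH(s-Bu)3 (2.5 equiv), THF, −78 °C to 0 °C; aq NH4Cl
Reagents that add atoms: none
Why: Bulky-hydride ketone reduction should deliver hydride to C6 from the α face, opposite the C5 side chain and the C7 silyloxy group, so that the 6β-alkoxide is cis to the ester arm and closes the cis-fused γ-lactone by intramolecular transesterification; the C3 ketone is reduced too (hydride anti to the C2 methyl, 3β-OH expected), which is of no consequence because C3 is re-oxidised in step 10.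

Step 9
Reactants: 14 silylene-protected 3β-hydroxy cis-γ-lactone benzyl ester
Product: 15 1β,3β,7β-trihydroxy lactone benzyl ester
Conditions: HF·pyridine, THF, 0 °C to rt
Reagents that add atoms: none
Why: Fluoride cleavage of the silylene acetal (Si–O to Si–F) releases the C1 and C7 hydroxyls without affecting the esters or any stereocentre.

Step 10
Reactants: 15 1β,3β,7β-trihydroxy lactone benzyl ester
Product: 16 1β-hydroxy-3,7-dioxo lactone benzyl ester
Conditions: Dess–Martin periodinane (3 equiv), CH2Cl2, 0 °C to rt
Reagents that add atoms: none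
Why: Dess–Martin oxidation converts the two secondary alcohols (C3, C7) into ketones and cannot touch the tertiary C1 hydroxyl, which erases the provisional C3 and C7 centres and places both carbonyls within reach of that hydroxyl.

Step 11
Reactants: 16 1β-hydroxy-3,7-dioxo lactone benzyl ester
Product: 17 1β,3α,7α-trihydroxy lactone benzyl ester
Conditions: Me4NBH(OAc)3 (6 equiv), MeCN–AcOH (1:1), −30 °C
Reagents that add atoms: none
Why: Hydroxyl-directed reduction (Evans–Saksena type) should bind the reagent to the 1β-hydroxyl and deliver hydride intramolecularly to the β faces of the α-keto (C7) and β-keto (C3) carbonyls, giving the 1,2-anti and 1,3-anti diols (7α-OH, 3α-OH) while the esters and the lactone stay inert.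

Step 12
Reactants: 17 1β,3α,7α-trihydroxy lactone benzyl ester
Product: 18 3α-O-triethylsilyl ether of 17
Conditions: Et3SiCl (1.1 equiv), imidazole, CH2Cl2, −40 °C
Reagents that add atoms: chlorotriethylsilane, CC[Si](Cl)(CC)CC
Why: Silyl ether formation should occur at the C3 hydroxyl, flanked by CH(CH3) and CH2, in preference to the C7 hydroxyl wedged between the quaternary C1 and C6, and the tertiary C1 hydroxyl is unreactive.

Step 13
Reactants: 18 3α-O-triethylsilyl ether of 17
Product: 19 7α-isobutyrate of 18
Conditions: (i-PrCO)2O, Et3N, DMAP (cat.), CH2Cl2, rt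
Reagents that add atoms: isobutyric anhydride, CC(C)C(=O)OC(=O)C(C)C
Why: DMAP-catalysed acylation (Steglich type) esterifies the only remaining secondary hydroxyl (C7) and spares the hindered tertiary C1 hydroxyl.

Step 14
Reactants: 19 7α-isobutyrate of 18
Product: 20 C1 carboxylic acid
Conditions: H2 (1 atm), Pd/C, EtOAc, rt
Reagents that add atoms: none
Why: Hydrogenolysis of the benzyl ester unmasks the C1 carboxylic acid as the only free acid, with the lactone, the isobutyrate and the silyl ether untouched (no alkene is present yet).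

Step 15
Reactants: 20 C1 carboxylic acid
Product: 21 S-ethyl thioester
Conditions: EtSH, EDC·HCl, DMAP (cat.), CH2Cl2, 0 °C to rt
Reagents that add atoms: ethanethiol, CCS
Why: Carbodiimide-mediated thioesterification (Steglich type) activates the acid as an S-ethyl thioester, and because the C3 oxygen is silylated the cis γ-hydroxyl cannot capture the acyl group as a bridged lactone.

Step 16
Reactants: 21 S-ethyl thioester; 22 (E)-prop-1-enylboronic acid
Product: 23 3-O-triethylsilyl ether of the target
Conditions: Pd2(dba)3 (cat.), P(2-furyl)3, CuTC [Cu(O2CC4H3S)] (1.5 equiv), THF, 50 °C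
Reagents that add atoms: none
Why: Liebeskind–Srogl coupling (thioester plus boronic acid under neutral conditions, the copper carboxylate taking up the thiolate) should give the (E)-enone with retention of alkene geometry and tolerate the lactone, the isobutyrate and the free tertiary hydroxyl.

Step 17
Reactants: 23 3-O-triethylsilyl ether of the target
Product: 24 CNP0268641.1
Conditions: HF·pyridine, THF–pyridine, 0 °C
Reagents that add atoms: none
Why: Buffered fluoride desilylation removes the triethylsilyl ether without base, so that neither acyl migration from C7 nor retro-aldol or elimination at the β-hydroxy ketone is provoked.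

**Compound list**
1 | reductic acid (2,3-dihydroxycyclopent-2-en-1-one) | O=C1CCC(O)=C1O | starting material
2 | 2-hydroxy-3-[(4-methoxybenzyl)oxy]cyclopent-2-en-1-one | O=C1CCC(OCc2ccc(OC)cc2)=C1O | intermediate
3 | methyl (R)-lactate | C[C@@H](O)C(=O)OC | starting material
4 | methyl (2R)-2-[(trifluoromethylsulfonyl)oxy]propanoate | C[C@@H](OS(=O)(=O)C(F)(F)F)C(=O)OC | intermediate
5 | methyl (2R)-2-{(1S)-3-hydroxy-4-[(4-methoxybenzyl)oxy]-2-oxocyclopent-3-en-1-yl}propanoate | COC(=O)[C@H](C)[C@@H]1CC(OCc2ccc(OC)cc2)=C(O)C1=O | intermediate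
6 | 2-oxobutanoic acid | CCC(=O)C(=O)O | starting material
7 | benzyl 2-oxobutanoate | CCC(=O)C(=O)OCc1ccccc1 | intermediate
8 | enol silyl triflate: benzyl (Z)-2-{[diisopropyl(trifluoromethylsulfonyloxy)silyl]oxy}but-2-enoate (not isolated) | C/C=C(/C(=O)OCc1ccccc1)O[Si](C(C)C)(C(C)C)OS(=O)(=O)C(F)(F)F | intermediate
9 | silicon-tethered enone–alkene: benzyl (Z)-2-{[({(4S)-4-[(2R)-1-methoxy-1-oxopropan-2-yl]-2-[(4-methoxybenzyl)oxy]-5-oxocyclopent-1-en-1-yl}oxy)diisopropylsilyl]oxy}but-2-enoate | COC(=O)[C@H](C)[C@@H]1CC(OCc2ccc(OC)cc2)=C(O[Si](C(C)C)(C(C)C)O/C(=C\C)C(=O)OCc3ccccc3)C1=O | intermediate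
10 | tetracyclic photoadduct (cyclobutane C3–C7–C1–C2 fused to the C6 cyclopentanone and to the dioxasilolane; C3 4-methoxybenzyl ether; C1–O and C2–CH3 exo; CO2Bn endo; cyclobutane anti to the C5 side chain) | COC(=O)[C@H](C)[C@@H]1C[C@@]2(OCc3ccc(OC)cc3)[C@H](C)[C@]4(C(=O)OCc5ccccc5)O[Si](C(C)C)(C(C)C)O[C@]24C1=O | intermediate
11 | cyclobutanol (C3–OH analogue of 10; not isolated) | COC(=O)[C@H](C)[C@@H]1C[C@@]2(O)[C@H](C)[C@]4(C(=O)OCc5ccccc5)O[Si](C(C)C)(C(C)C)O[C@]24C1=O | intermediate
12 | benzyl 1β,7β-O,O-(diisopropylsilylene)-1,7-dihydroxy-5β-[(2R)-1-methoxy-1-oxopropan-2-yl]-2β-methyl-3,6-dioxocycloheptane-1-carboxylate | O=C(OCc1ccccc1)[C@]2(O[Si]3(C(C)C)C(C)C)[C@@H](C)C(=O)C[C@@H]([C@@H](C)C(=O)OC)C(=O)[C@H]2O3 | intermediate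
13 | 3β,6β-dihydroxy methyl ester (silylene on the C1 and C7 oxygens; not isolated) | O=C(OCc1ccccc1)[C@]2(O[Si]3(C(C)C)C(C)C)[C@@H](C)[C@@H](O)C[C@@H]([C@@H](C)C(=O)OC)[C@@H](O)[C@H]2O3 | intermediate
14 | silylene-protected 3β-hydroxy cis-γ-lactone benzyl ester | O=C(OCc1ccccc1)[C@]2(O[Si]3(C(C)C)C(C)C)[C@@H](C)[C@@H](O)C[C@@H]4[C@@H](OC(=O)[C@@H]4C)[C@H]2O3 | intermediate
15 | 1β,3β,7β-trihydroxy lactone benzyl ester | O=C(OCc1ccccc1)[C@]2(O)[C@@H](C)[C@@H](O)C[C@@H]3[C@@H](OC(=O)[C@@H]3C)[C@H]2O | intermediate
16 | 1β-hydroxy-3,7-dioxo lactone benzyl ester | O=C(OCc1ccccc1)[C@]2(O)[C@@H](C)C(=O)C[C@@H]3[C@@H](OC(=O)[C@@H]3C)C2=O | intermediate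
17 | 1β,3α,7α-trihydroxy lactone benzyl ester | O=C(OCc1ccccc1)[C@]2(O)[C@@H](C)[C@H](O)C[C@@H]3[C@@H](OC(=O)[C@@H]3C)[C@@H]2O | intermediate
18 | 3α-O-triethylsilyl ether of 17 | O=C(OCc1ccccc1)[C@]2(O)[C@@H](C)[C@H](O[Si](CC)(CC)CC)C[C@@H]3[C@@H](OC(=O)[C@@H]3C)[C@@H]2O | intermediate
19 | 7α-isobutyrate of 18 | O=C(OCc1ccccc1)[C@]2(O)[C@@H](C)[C@H](O[Si](CC)(CC)CC)C[C@@H]3[C@@H](OC(=O)[C@@H]3C)[C@@H]2OC(=O)C(C)C | intermediate
20 | C1 carboxylic acid (1β-OH, 3α-OSiEt3, 7α-isobutyrate, cis-lactone) | OC(=O)[C@]2(O)[C@@H](C)[C@H](O[Si](CC)(CC)CC)C[C@@H]3[C@@H](OC(=O)[C@@H]3C)[C@@H]2OC(=O)C(C)C | intermediate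
21 | S-ethyl thioester of 20 | CCSC(=O)[C@]2(O)[C@@H](C)[C@H](O[Si](CC)(CC)CC)C[C@@H]3[C@@H](OC(=O)[C@@H]3C)[C@@H]2OC(=O)C(C)C | intermediate
22 | (E)-prop-1-enylboronic acid | C/C=C/B(O)O | starting material
23 | 3-O-triethylsilyl ether of the target | C/C=C/C(=O)[C@]1(O)[C@@H](C)[C@H](O[Si](CC)(CC)CC)C[C@@H]2[C@@H](OC(=O)[C@@H]2C)[C@@H]1OC(=O)C(C)C | intermediate
24 | CNP0268641.1 | C/C=C/C(=O)[C@]1(O)[C@@H](C)[C@H](O)C[C@@H]2[C@@H](OC(=O)[C@@H]2C)[C@@H]1OC(=O)C(C)C | target

**Step count and risk**
Total step count: 17. Longest linear sequence: 15 steps (1, 3, 5–17, from reductic acid).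

Steps most likely to fail:

- Step 6 (key photocycloaddition). The triplet may decay by E/Z isomerisation of the enol ether, the labile bis-enol silyl ketal may be cleaved, or closure of a cyclobutane with three fully substituted carbons may be too slow, so that little cycloadduct forms. Fallback, setting out from 5 and 7 and coming back at 15: 5 is silylated (Et3SiCl, imidazole) to the triethylsilyl ether F1, and 7 is converted (Et3SiOTf, Et3N) into benzyl (Z)-2-(triethylsilyloxy)but-2-enoate F2. Irradiation of F1 with an excess of F2 (300 nm) is an intermolecular enone–alkene [2+2] that should favour the head-to-head cyclobutane F3 anti to the C5 side chain; the isomer with the C1 silyloxy group exo is taken on after chromatography. DDQ then gives the bis(triethylsilyl) cycloheptanedione F4 by the same retro-aldol opening, LiBH(s-Bu)3 gives the hydroxy lactone F5, and HF·pyridine removes both silyl groups to give 15.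
- Step 3 (dianion alkylation). The enol oxyanion may be alkylated on oxygen, proton transfer may quench the α′-enolate, and the ring carbon may form with poor diastereoselection. Fallback, setting out from 2 and coming back at 5: 2 is protected (t-BuMe2SiCl, imidazole) as the tert-butyldimethylsilyl ether F6, whose mono-enolate (LiN(i-Pr)2, 1.05 equiv, THF, −78 °C) is alkylated with 4 to the alkylated silyl ether F7; HF·pyridine then frees the enol hydroxyl to give 5, and the unwanted ring epimer is equilibrated with DBU and recycled.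
- Step 16 (Liebeskind–Srogl coupling). Acyl–sulfur insertion of zerovalent palladium at the hindered tertiary α-hydroxy thioester may be slow, and the alkenylboronic acid may protodeboronate or homocouple before transmetalation. Fallback, setting out from 20 and coming back at 23: 20 is converted (2,2′-dipyridyl disulfide, PPh3, MeCN) into the S-(pyridin-2-yl) thioester F8, which is treated with (E)-CH3CH=CHMgBr (2.2 equiv, THF, −78 °C); chelation-assisted acyl substitution at the pyridyl thioester should outrun attack on the lactone and the isobutyrate and give 23.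

**Further compounds**
F1 | step 6 | triethylsilyl ether of 5 | COC(=O)[C@H](C)[C@@H]1CC(OCc2ccc(OC)cc2)=C(O[Si](CC)(CC)CC)C1=O
F2 | step 6 | benzyl (Z)-2-(triethylsilyloxy)but-2-enoate | C/C=C(/C(=O)OCc1ccccc1)O[Si](CC)(CC)CC
F3 | step 6 | head-to-head cyclobutane (bis(triethylsilyl) analogue of 10) | COC(=O)[C@H](C)[C@@H]1C[C@@]2(OCc3ccc(OC)cc3)[C@H](C)[C@](C(=O)OCc4ccccc4)(O[Si](CC)(CC)CC)[C@@]2(O[Si](CC)(CC)CC)C1=O
F4 | step 6 | bis(triethylsilyl) cycloheptanedione (analogue of 12) | O=C(OCc1ccccc1)[C@]2(O[Si](CC)(CC)CC)[C@@H](C)C(=O)C[C@@H]([C@@H](C)C(=O)OC)C(=O)[C@H]2O[Si](CC)(CC)CC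
F5 | step 6 | bis(triethylsilyl) hydroxy lactone (analogue of 14) | O=C(OCc1ccccc1)[C@]2(O[Si](CC)(CC)CC)[C@@H](C)[C@@H](O)C[C@@H]3[C@@H](OC(=O)[C@@H]3C)[C@H]2O[Si](CC)(CC)CC
F6 | step 3 | tert-butyldimethylsilyl ether of 2 | O=C1CCC(OCc2ccc(OC)cc2)=C1O[Si](C)(C)C(C)(C)C
F7 | step 3 | tert-butyldimethylsilyl ether of 5 | COC(=O)[C@H](C)[C@@H]1CC(OCc2ccc(OC)cc2)=C(O[Si](C)(C)C(C)(C)C)C1=O
F8 | step 16 | S-(pyridin-2-yl) thioester of 20 | O=C(Sc1ccccn1)[C@]2(O)[C@@H](C)[C@H](O[Si](CC)(CC)CC)C[C@@H]3[C@@H](OC(=O)[C@@H]3C)[C@@H]2OC(=O)C(C)C
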